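**Time of reading.** The excess read at 2.5 h sums up the whole run, not its last moment. So you can replace the falling left-handed substrate by its mean over the run.

| setting | oak | spring | midnight | autumn | dusk |
|---|---|---|---|---|---|
| left-handed substrate | 0.80 M | 0.80 M | 0.80 M | 0.80 M | 0.80 M |
| right-handed substrate | 0.80 M | 0.80 M | 0.80 M | 0.80 M | 0.80 M |
| coupling partner | 0.80 M | 0.800 M | 0.800 M | 0.800 M | 0.800 M |
| free catalyst | 96 mM | 64 mM | 64 mM | 64 mM | 64 mM |
| temperature | 95 °C | 95 °C | 140 °C | 110 °C | 125 °C |
| remark | run made earlier |  |  |  |  |
| time |  | 2.5 h | 2.5 h | 2.5 h | 2.5 h |

oak run (percent of the left-handed substrate and right-handed substrate together charged)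

| time / min | left-handed product / % | right-handed product / % |
|---|---|---|
| 8.00 | 1.6 | 0 |
| 15.0 | 1.5 | 0 |
| 25.0 | 3.4 | 0 |
| 30.0 | 4.3 | 0 |
| 40.0 | 4.6 | 1.2 |
| 50.0 | 5.3 | 0.6 |

(each reading ± 0.5 percentage points)

- free catalyst is single-handed; left-handed substrate and right-handed substrate are mirror images of each other, charged as a racemate, each of them at the stated concentration
- the earlier runs do not show what temperature does; that part of a forecast is a guess
- an excess is the difference of the two amounts in percent of their sum
- an excess is below zero if the other one leads
- no earlier run changes the charge of free catalyst; that part of a forecast is a guess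

- the best flask by excess of left-handed product over right-handed product; "all alike" if 1.5 percentage points covers them all (spring / midnight / autumn / dusk / all alike)
- excess of left-handed product over right-handed product at the end, spring
- excess of left-handed product over right-handed product at the end, midnight
- excess of left-handed product over right-handed product at the end, autumn
- excess of left-handed product over right-handed product at the end, dusk

**Pooled ratio.** Sum the oak readings of left-handed product and divide by the sum for right-handed product: you get 11.5. Call this the pooled ratio, a selectivity factor as read. It is loose, since its lower sum rests on 1.2% and 0.6%, each with a scatter of 0.5 percentage points.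

**Spring reckoned.** Take the oak pace to its last reading and guess first order in free catalyst. My estimate for spring at the end is then 10.6% left-handed product. Left-handed substrate is half of the substrate charged, so on a straight fall its mean is 89.4% of its charge. Holding the right-handed substrate unchanged, the ratio becomes 10.3 and my excess 82.3%. The exact curve gives 10.3, about the same, so the mean costs little.

**Turned round.** For "all alike", every flask must stay within 1.5 points of spring. That lower edge is a ratio of 9.40. With the pooled ratio unchanged, a flask reaches it at 18.3% left-handed product, which is more than my estimate of 10.6% for spring. Heat is a guess here; mine is that hotter flasks cross that line and spring stays best.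

**The forecast.** It gave spring 78%, midnight 55%, autumn 72% and dusk 64%: "Spring should be best, though the temperature effects remain guesses".

**The flask.** Spring is best at 88.6%, ahead of autumn at 81.9%, dusk at 72.8% and midnight at 61.1%; spring holds 9.66% left-handed product at 2.50 h.

    coupling partner + free catalyst + left-handed substrate → free catalyst + left-handed product (k = 0.0820 M⁻² min⁻¹, Ea = 58.0 kJ mol⁻¹)
    coupling partner + free catalyst + right-handed substrate → free catalyst + right-handed product (k = 0.00710 M⁻² min⁻¹, Ea = 94.0 kJ mol⁻¹)
    2 free catalyst → spent catalyst (k = 0.0570 M⁻¹ min⁻¹, Ea = 71.0 kJ mol⁻¹)
    free catalyst ⇌ dormant form (K = 1.10, k = 0.00240 min⁻¹, Ea = 125 kJ mol⁻¹, ΔH = −46.0 kJ mol⁻¹)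
    (constants at 110 °C)

**Ratio reused.** Turned back through the mean, spring's excess gives a pooled ratio of 18.3, higher than the oak reading. Carry it to spring at 25.0 h, which holds 24.5% left-handed product: the ratio is 13.8 and the excess 86.5%. Spring stands at 86.3% then.

The data were computed on assumed constants, noise included.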